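Drimane numbering is used (ring A: C1–C5, C10; ring B: C5–C10; C11 on C9). Ring B is a cyclohexene with a C7=C8 double bond, the retron of a Diels–Alder reaction: cutting C5–C6 and C9–C10 leaves an (E)-2-methyl enal that carries C1, C10, C5 and a masked C4–C3–C2 chain, and the vinylallene 3-methylpenta-1,2,4-triene (C6–C9, C11). A chiral oxazaborolidinium-catalysed cycloaddition closes ring B, sets quaternary C10 and C5 (H-5 anti to the C10 methyl, from the E alkene) and leaves an exocyclic C9=C11 alkene. Aldol condensation then closes ring A; hydroboration sets C9 before the coumarin is attached.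

Key step: step 4

Assumption: the oxazaborolidinium cation is taken to discriminate the faces of this α,β-disubstituted enal as it does those of 2-substituted acroleins (the (S)-catalyst leading to attack on the Cα-re face), so the (R)-catalyst is specified; the geminal methyl groups are added after the cycloaddition so that the enal β-carbon stays unhindered.

Step 1
Reactants: 1 ethyl 2-(2-methyl-1,3-dioxolan-2-yl)acetate
Product: 2 (2-methyl-1,3-dioxolan-2-yl)acetaldehyde
Conditions: i-Bu2AlH (1.05 equiv), CH2Cl2, −78 °C; aqueous sodium potassium tartrate work-up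
Reagents that add atoms: none
Why: Partial ester reduction with i-Bu2AlH at low temperature should stop at the aluminium hemiacetal, which releases the aldehyde on work-up while the dioxolane is untouched.

Step 2
Reactants: 2 (2-methyl-1,3-dioxolan-2-yl)acetaldehyde; 3 2-(triphenylphosphoranylidene)propanal
Product: 4 (2E)-2-methyl-4-(2-methyl-1,3-dioxolan-2-yl)but-2-enal
Conditions: toluene, 90 °C
Reagents that add atoms: none
Why: Wittig olefination with the stabilised formyl ylide should be E-selective and stop after one homologation, because the α-branched conjugated enal formed is far less electrophilic than 2.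

Step 3
Reactants: 5 1-bromobut-2-yne; 6 vinylmagnesium bromide
Product: 7 3-methylpenta-1,2,4-triene
Conditions: CuBr·SMe2 (5 mol %), THF, −40 → 0 °C; pentane extraction, water washes to remove THF, distillation; the volatile triene is taken up in CH2Cl2
Reagents that add atoms: none
Why: Copper-catalysed SN2′ substitution of the propargylic bromide should deliver the vinyl group to the methyl-bearing alkyne carbon and give the allene.

Step 4
Reactants: 4 (2E)-2-methyl-4-(2-methyl-1,3-dioxolan-2-yl)but-2-enal; 7 3-methylpenta-1,2,4-triene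
Product: 8 (1R,6R)-1,3-dimethyl-2-methylidene-6-[(2-methyl-1,3-dioxolan-2-yl)methyl]cyclohex-3-ene-1-carbaldehyde
Conditions: (R)-3,3-diphenyl-1-(2-methylphenyl)tetrahydro-1H,3H-pyrrolo[1,2-c][1,3,2]oxazaborole (20 mol %) protonated with HN(SO2CF3)2 (18 mol %), CH2Cl2, −78 → −40 °C, diene in excess
Reagents that add atoms: none
Why: The enal, bound through its carbonyl oxygen to the boron cation in the s-trans form, and the s-cis diene unit C6=C7–C8=C9 of 7 should combine in a concerted, asynchronous [4+2] cycloaddition in which C5–C6 forms ahead of C9–C10; the closest known reaction type is the enantioselective Diels–Alder reaction of 2-substituted enals under chiral oxazaborolidinium catalysis, with a vinylallene as the diene. Ring B is the only ring closed, in the suprafacial six-membered cycloaddition mode. C5 and quaternary C10 arise together: the E geometry of 4 places H-5 anti to the C10 methyl group (the later trans ring fusion), and the catalyst, which should shield the Cα-re face, directs the diene to the Cα-si face and so fixes the absolute configuration (1R,6R). C9 stays trigonal, so no endo/exo selectivity is needed. The step needs orientational selectivity, secured by the allenyl terminus acting as a 1-alkyl-type donor that makes the vinyl CH2 (C6) the nucleophilic end for the enal β-carbon and by the small sp carbon C9 being the better partner for the carbon that becomes quaternary, and it needs periselectivity, secured because only the allene double bond conjugated with the vinyl group can take part and the s-trans-locked diene of 8 cannot react again.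

Step 5
Reactants: 8 (1R,6R)-1,3-dimethyl-2-methylidene-6-[(2-methyl-1,3-dioxolan-2-yl)methyl]cyclohex-3-ene-1-carbaldehyde
Product: 11 (4aS,8aR)-4a,6-dimethyl-5-methylidene-4a,5,8,8a-tetrahydronaphthalen-2(1H)-one, via keto aldehyde 9 (not isolated), via aldol adduct 10 (not isolated)
Conditions: pyridinium p-toluenesulfonate, THF/H2O (4:1), 50 °C; solvent removed; then KOH, MeOH, 25 → 60 °C
Reagents that add atoms: water, O
Why: Mild acetal hydrolysis should unveil the methyl ketone, whose methyl-side enolate can only attack the non-enolisable aldehyde in a six-membered intramolecular aldol condensation that closes ring A, the trans ring fusion being already fixed by C5 and C10.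

Step 6
Reactants: 11 (4aS,8aR)-4a,6-dimethyl-5-methylidene-4a,5,8,8a-tetrahydronaphthalen-2(1H)-one
Product: 13 (4aR,8aS)-1,1,4a,6-tetramethyl-5-methylidene-4a,5,8,8a-tetrahydronaphthalen-2(1H)-one, via monomethyl enone 12 (not isolated)
Conditions: KOt-Bu (3 equiv), MeI (6 equiv), THF, 0 → 25 °C
Reagents that add atoms: iodomethane, CI
Why: C4 is the only enolisable position of the enone (the γ-carbon C10 is quaternary), so exhaustive α′-alkylation of the cross-conjugated enolate should install the geminal methyl groups without creating a stereocentre.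

Step 7
Reactants: 13 (4aR,8aS)-1,1,4a,6-tetramethyl-5-methylidene-4a,5,8,8a-tetrahydronaphthalen-2(1H)-one
Product: 14 (4aR,8aS)-1,1,4a,6-tetramethyl-5-methylidene-3,4,4a,5,8,8a-hexahydronaphthalen-2(1H)-one
Conditions: [(Ph3P)CuH]6 (5 mol %), PhMe2SiH (1.5 equiv), t-BuOH (1.5 equiv), toluene, 25 °C
Reagents that add atoms: none
Why: Copper hydride conjugate reduction should add hydride 1,4 to the enone, with protonation of the copper enolate by t-BuOH, and leave the unpolarised diene untouched.

Step 8
Reactants: 14 (4aR,8aS)-1,1,4a,6-tetramethyl-5-methylidene-3,4,4a,5,8,8a-hexahydronaphthalen-2(1H)-one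
Product: 15 (2R,4aR,8aS)-1,1,4a,6-tetramethyl-5-methylidene-1,2,3,4,4a,5,8,8a-octahydronaphthalen-2-ol
Conditions: NaBH4, MeOH, 0 °C
Reagents that add atoms: none
Why: Diastereoselective carbonyl reduction: hydride should attack C3 axially on the face that carries only the axial hydrogens at C1 and C5, away from the axial C4 methyl group, giving the equatorial alcohol cis to the C10 methyl group, as is usual for 4,4-dimethyl-3-ketones of trans-decalins.

Step 9
Reactants: 15 (2R,4aR,8aS)-1,1,4a,6-tetramethyl-5-methylidene-1,2,3,4,4a,5,8,8a-octahydronaphthalen-2-ol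
Product: 16 (2R,4aR,8aS)-1,1,4a,6-tetramethyl-5-methylidene-1,2,3,4,4a,5,8,8a-octahydronaphthalen-2-yl acetate
Conditions: Ac2O, pyridine, 4-(dimethylamino)pyridine (cat.), CH2Cl2, 25 °C
Reagents that add atoms: acetic anhydride, CC(=O)OC(C)=O
Why: Nucleophile-catalysed acylation of the secondary alcohol should proceed with retention at C3.

Step 10
Reactants: 16 (2R,4aR,8aS)-1,1,4a,6-tetramethyl-5-methylidene-1,2,3,4,4a,5,8,8a-octahydronaphthalen-2-yl acetate
Product: 18 (2R,4aR,5R,8aS)-5-(hydroxymethyl)-1,1,4a,6-tetramethyl-1,2,3,4,4a,5,8,8a-octahydronaphthalen-2-yl acetate, via alkylborane 17 (not isolated)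
Conditions: 9-borabicyclo[3.3.1]nonane, THF, 0 → 25 °C; then NaBO3·4H2O, H2O, 25 °C
Reagents that add atoms: 9-borabicyclo[3.3.1]nonane, B1C2CCCC1CCC2 (its boron stays only in 17); sodium perborate, [Na+].[Na+].O[B-]1(O)OO[B-](O)(O)OO1 (gives the hydroxyl oxygen)
Why: Hydroboration–oxidation: the bulky borane should place boron on terminal C11 of the exocyclic alkene and hydrogen on C9 from the face opposite the axial C10 methyl group (syn addition), which sets C9, and perborate should oxidise the C–B bond with retention without cleaving the acetate.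

Step 11
Reactants: 18 (2R,4aR,5R,8aS)-5-(hydroxymethyl)-1,1,4a,6-tetramethyl-1,2,3,4,4a,5,8,8a-octahydronaphthalen-2-yl acetate; 19 umbelliferone (7-hydroxy-2H-chromen-2-one)
Product: 20 7-{[(1R,4aS,6R,8aR)-6-(acetyloxy)-2,5,5,8a-tetramethyl-1,4,4a,5,6,7,8,8a-octahydronaphthalen-1-yl]methoxy}-2H-chromen-2-one
Conditions: PPh3, diisopropyl azodicarboxylate, THF, 0 → 25 °C
Reagents that add atoms: none
Why: Mitsunobu etherification: the acidic phenol should displace the alkoxyphosphonium ion of the primary alcohol by SN2 at C11, which is not a stereocentre.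

Compound list
1 | ethyl 2-(2-methyl-1,3-dioxolan-2-yl)acetate | CCOC(=O)CC1(C)OCCO1 | starting material
2 | (2-methyl-1,3-dioxolan-2-yl)acetaldehyde | O=CCC1(C)OCCO1 | intermediate
3 | 2-(triphenylphosphoranylidene)propanal | CC(C=O)=P(c1ccccc1)(c1ccccc1)c1ccccc1 | starting material
4 | (2E)-2-methyl-4-(2-methyl-1,3-dioxolan-2-yl)but-2-enal | O=C/C(C)=C/CC1(C)OCCO1 | intermediate
5 | 1-bromobut-2-yne | CC#CCBr | starting material
6 | vinylmagnesium bromide | C=C[Mg]Br | starting material
7 | 3-methylpenta-1,2,4-triene | C=C=C(C)C=C | intermediate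
8 | (1R,6R)-1,3-dimethyl-2-methylidene-6-[(2-methyl-1,3-dioxolan-2-yl)methyl]cyclohex-3-ene-1-carbaldehyde | O=C[C@@]1(C)C(=C)C(C)=CC[C@@H]1CC2(C)OCCO2 | intermediate
9 | (1R,6R)-1,3-dimethyl-2-methylidene-6-(2-oxopropyl)cyclohex-3-ene-1-carbaldehyde | O=C[C@@]1(C)C(=C)C(C)=CC[C@@H]1CC(C)=O | intermediate
10 | (4aR,8aR)-4-hydroxy-4a,6-dimethyl-5-methylidene-3,4,4a,5,8,8a-hexahydronaphthalen-2(1H)-one (C4 epimers) | O=C1CC(O)[C@@]2(C)C(=C)C(C)=CC[C@@H]2C1 | intermediate
11 | (4aS,8aR)-4a,6-dimethyl-5-methylidene-4a,5,8,8a-tetrahydronaphthalen-2(1H)-one | O=C1C=C[C@@]2(C)C(=C)C(C)=CC[C@@H]2C1 | intermediate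
12 | (4aR,8aR)-1,4a,6-trimethyl-5-methylidene-4a,5,8,8a-tetrahydronaphthalen-2(1H)-one (C1 epimers) | O=C1C=C[C@@]2(C)C(=C)C(C)=CC[C@@H]2C1C | intermediate
13 | (4aR,8aS)-1,1,4a,6-tetramethyl-5-methylidene-4a,5,8,8a-tetrahydronaphthalen-2(1H)-one | O=C1C=C[C@@]2(C)C(=C)C(C)=CC[C@@H]2C1(C)C | intermediate
14 | (4aR,8aS)-1,1,4a,6-tetramethyl-5-methylidene-3,4,4a,5,8,8a-hexahydronaphthalen-2(1H)-one | O=C1CC[C@@]2(C)C(=C)C(C)=CC[C@@H]2C1(C)C | intermediate
15 | (2R,4aR,8aS)-1,1,4a,6-tetramethyl-5-methylidene-1,2,3,4,4a,5,8,8a-octahydronaphthalen-2-ol | O[C@@H]1CC[C@@]2(C)C(=C)C(C)=CC[C@@H]2C1(C)C | intermediate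
16 | (2R,4aR,8aS)-1,1,4a,6-tetramethyl-5-methylidene-1,2,3,4,4a,5,8,8a-octahydronaphthalen-2-yl acetate | CC(=O)O[C@@H]1CC[C@@]2(C)C(=C)C(C)=CC[C@@H]2C1(C)C | intermediate
17 | (2R,4aS,5R,8aS)-5-[(9-borabicyclo[3.3.1]nonan-9-yl)methyl]-1,1,4a,6-tetramethyl-1,2,3,4,4a,5,8,8a-octahydronaphthalen-2-yl acetate | CC(=O)O[C@@H]1CC[C@@]2(C)[C@H](CB3C4CCCC3CCC4)C(C)=CC[C@@H]2C1(C)C | intermediate
18 | (2R,4aR,5R,8aS)-5-(hydroxymethyl)-1,1,4a,6-tetramethyl-1,2,3,4,4a,5,8,8a-octahydronaphthalen-2-yl acetate | CC(=O)O[C@@H]1CC[C@@]2(C)[C@H](CO)C(C)=CC[C@@H]2C1(C)C | intermediate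
19 | umbelliferone (7-hydroxy-2H-chromen-2-one) | Oc1ccc2ccc(=O)oc2c1 | starting material
20 | 7-{[(1R,4aS,6R,8aR)-6-(acetyloxy)-2,5,5,8a-tetramethyl-1,4,4a,5,6,7,8,8a-octahydronaphthalen-1-yl]methoxy}-2H-chromen-2-one | CC(=O)O[C@@H]1CC[C@@]2(C)[C@H](COc3ccc4ccc(=O)oc4c3)C(C)=CC[C@@H]2C1(C)C | target

Total step count: 11. Longest linear sequence: 10 steps (steps 1, 2 and 4 to 11).

Steps most likely to fail

Step 4. The vinylallene may oligomerise under the strong Lewis acid, the enal β-carbon may bond to the central allene carbon (wrong orientation), and facial discrimination for the α,β-disubstituted enal may be poor. The fallback sets out from 4 and returns at 8. Commercial (2E)-3-methylpent-2-en-4-yn-1-ol would be semi-hydrogenated (H2, Pd/CaCO3 poisoned with Pb(OAc)2, quinoline) to (2E)-3-methylpenta-2,4-dien-1-ol F1 and converted with (PhS)2 and PBu3 into phenyl (2E)-3-methylpenta-2,4-dien-1-yl sulfide F2. The same catalysed cycloaddition of this stable E-diene with 4 should give the sulfide adduct F3, whose C9 epimers are both usable. Oxidation with NaIO4 to the sulfoxide F4 and thermal syn-elimination (toluene, 110 °C, CaCO3) would then unveil the exocyclic alkene of 8.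

Step 10. Addition of the bulky borane next to quaternary C10 may be sluggish, and 1,4-addition across the diene or hydrogen delivery to C9 from the methyl-bearing face may compete. The fallback sets out from 16 and returns at 18. Hydrosilylation with HSi(OEt)3 and Pt2[(CH2=CHSiMe2)2O]3 should place the small silyl group on C11, giving the triethoxysilane F5, and Tamao–Fleming oxidation (KF, KHCO3, H2O2, THF/MeOH) would convert the C–Si bond into the C–OH bond of 18 with retention.

Step 11. Activation of the β-branched, homoallylic C11 oxygen may end in elimination back to the exocyclic diene instead of substitution. The fallback sets out from 18 and returns at 20. The roles are reversed, so that C11 is never activated: the alcohol is coupled as the nucleophile with commercial 7-bromo-2H-chromen-2-one (O=c1ccc2ccc(Br)cc2o1) in a palladium-catalysed C–O cross-coupling ([Pd(C3H5)Cl]2, the biaryl phosphine RockPhos, Cs2CO3, toluene, 90 °C).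

Further compounds
F1 | step 4 | (2E)-3-methylpenta-2,4-dien-1-ol | C=CC(/C)=C/CO
F2 | step 4 | phenyl (2E)-3-methylpenta-2,4-dien-1-yl sulfide | C=CC(/C)=C/CSc1ccccc1
F3 | step 4 | (1R,6R)-1,3-dimethyl-6-[(2-methyl-1,3-dioxolan-2-yl)methyl]-2-[(phenylsulfanyl)methyl]cyclohex-3-ene-1-carbaldehyde (C2 epimers) | O=C[C@@]1(C)C(CSc2ccccc2)C(C)=CC[C@@H]1CC3(C)OCCO3
F4 | step 4 | (1R,6R)-2-[(benzenesulfinyl)methyl]-1,3-dimethyl-6-[(2-methyl-1,3-dioxolan-2-yl)methyl]cyclohex-3-ene-1-carbaldehyde (C2 and sulfur epimers) | O=C[C@@]1(C)C(CS(=O)c2ccccc2)C(C)=CC[C@@H]1CC3(C)OCCO3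
F5 | step 10 | (2R,4aR,5R,8aS)-1,1,4a,6-tetramethyl-5-[(triethoxysilyl)methyl]-1,2,3,4,4a,5,8,8a-octahydronaphthalen-2-yl acetate | CC(=O)O[C@@H]1CC[C@@]2(C)[C@H](C[Si](OCC)(OCC)OCC)C(C)=CC[C@@H]2C1(C)C
F0 | step 11 | none | none
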